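**Strategy.** The lower flavan is disconnected across its pyran ring F at O1–C8a and C4–C4a. The key step exploits the two adjacent ring-D carbons C4a and C8a, flanked by the C5 oxygen and the C8 interflavan carbon: they are carried as an aryne, generated from an aryl triflate already joined through C8 to C4 of perbenzylated epicatechin. A syn-configured lithium alkoxide bearing a γ-tosylate adds through oxygen to C8a, steered by the C5 benzyloxy group, and the resulting C4a aryllithium displaces the tosylate. One operation thus forges both bonds and closes ring F with both lower stereocentres in place, these coming from an Evans syn-glycolate aldol. Hydrogenolysis of nine benzyl ethers completes the synthesis.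

Key step: step 9

Remark: the target is read as epicatechin-(4β→8)-epiafzelechin (2,3-cis in both units, 3,4-trans in the upper unit; upper unit rings A, C, B; lower unit rings D, F, E). Compounds 6 and 10 are assumed to be purchasable.

Step 1
Reactants: 1 (−)-epicatechin
Product: 2 5,7,3',4'-tetra-O-benzyl-(−)-epicatechin
Conditions: BnBr (4.4 equiv), K2CO3, DMF, 0 °C → rt
Reagents that add atoms: benzyl bromide, BrCc1ccccc1
Why: Williamson etherification in which K2CO3 ionises only the four phenols, so the secondary 3-OH stays free and the mild base avoids ring opening and epimerisation at C2.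

Step 2
Reactants: 2 5,7,3',4'-tetra-O-benzyl-(−)-epicatechin
Product: 3 3,5,7,3',4'-penta-O-benzyl-(−)-epicatechin
Conditions: NaH, BnBr, Bu4NI (cat.), DMF, 0 °C → rt
Reagents that add atoms: benzyl bromide, BrCc1ccccc1
Why: Williamson etherification of the secondary alkoxide; with every phenol capped no quinone methide can form, so C2 and C3 keep their configuration.

Step 3
Reactants: 3 3,5,7,3',4'-penta-O-benzyl-(−)-epicatechin
Product: 5 4β-(2-ethoxyethoxy)-3,5,7,3',4'-penta-O-benzyl-(−)-epicatechin, via flavan-4-ylium DDQH salt 4 (not isolated)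
Conditions: DDQ (2 equiv), 2-ethoxyethanol (5 equiv), CH2Cl2, rt
Reagents that add atoms: 2-ethoxyethanol, CCOCCO
Why: DDQ benzylic oxidation, in which hydride transfer from C4 (activated by the 5,7-dioxygenated ring A) to the quinone gives the flavan-4-ylium hydroquinone-monoanion ion pair 4 and the alcohol should capture the cation on the β face, anti to the 3-benzyloxy and 2-aryl groups (3,4-trans).

Step 4
Reactants: 5 4β-(2-ethoxyethoxy)-3,5,7,3',4'-penta-O-benzyl-(−)-epicatechin; 6 3,5-bis(benzyloxy)phenol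
Product: 8 4β-[2,4-bis(benzyloxy)-6-hydroxyphenyl]-3,5,7,3',4'-penta-O-benzyl-(−)-epicatechin, via flavan-4-ylium triflate 7 (not isolated)
Conditions: 6 (4 equiv), TMSOTf (0.2 equiv), CH2Cl2, −78 → −40 °C
Reagents that add atoms: none
Why: Lewis-acid Friedel–Crafts arylation in which TMSOTf silylates the C4 ether oxygen and expels the trimethylsilyl ether of 2-ethoxyethanol to give flavan-4-ylium triflate 7, the excess phenol should attack through a carbon ortho to its hydroxyl (less hindered than the carbon between the two benzyloxy groups and present twice), approach from the β face anti to the C3 and C2 substituents sets the 4β (3,4-trans) centre of the target, and the TfOH released cleaves the silyl ether so that TMSOTf is regenerated and 2-ethoxyethanol is set free.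

Step 5
Reactants: 8 4β-[2,4-bis(benzyloxy)-6-hydroxyphenyl]-3,5,7,3',4'-penta-O-benzyl-(−)-epicatechin
Product: 9 3,5-bis(benzyloxy)-2-[3,5,7,3',4'-penta-O-benzyl-(−)-epicatechin-4β-yl]phenyl trifluoromethanesulfonate
Conditions: Tf2O (1.2 equiv), pyridine, CH2Cl2, 0 °C
Reagents that add atoms: trifluoromethanesulfonic anhydride, O=S(=O)(OS(=O)(=O)C(F)(F)F)C(F)(F)F
Why: O-sulfonylation of the only free hydroxyl turns the future C8a oxygen into a leaving group beside the acidic H4a; no stereocentre is touched.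

Step 6
Reactants: 10 (S)-4-benzyl-3-[(benzyloxy)acetyl]oxazolidin-2-one; 11 4-(benzyloxy)benzaldehyde
Product: 13 (S)-4-benzyl-3-[(2S,3R)-2-(benzyloxy)-3-[4-(benzyloxy)phenyl]-3-hydroxypropanoyl]oxazolidin-2-one, via boron enolate 12 (not isolated)
Conditions: Bu2BOTf, Et3N, CH2Cl2, −78 → 0 °C; then pH 7 buffer, MeOH, H2O2, 0 °C
Reagents that add atoms: none
Why: Evans syn-glycolate aldol in which soft enolisation gives the (Z)-boron enolate 12, which should react through a chair Zimmerman–Traxler transition state on the face away from the auxiliary benzyl group and so set the 2,3-syn (2S,3R) pair that becomes C3 and C2 of the lower unit.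

Step 7
Reactants: 13 (S)-4-benzyl-3-[(2S,3R)-2-(benzyloxy)-3-[4-(benzyloxy)phenyl]-3-hydroxypropanoyl]oxazolidin-2-one
Product: 14 (1R,2R)-2-(benzyloxy)-1-[4-(benzyloxy)phenyl]propane-1,3-diol
Conditions: LiBH4, THF, MeOH (2 equiv), 0 °C
Reagents that add atoms: none
Why: Reductive cleavage of the N-acyl oxazolidinone by hydride attack on the exocyclic carbonyl gives the primary alcohol without touching either stereocentre, and the auxiliary is recovered.

Step 8
Reactants: 14 (1R,2R)-2-(benzyloxy)-1-[4-(benzyloxy)phenyl]propane-1,3-diol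
Product: 15 (2R,3R)-2-(benzyloxy)-3-[4-(benzyloxy)phenyl]-3-hydroxypropyl 4-methylbenzenesulfonate
Conditions: TsCl (1.05 equiv), Et3N, DMAP (cat.), CH2Cl2, 0 °C
Reagents that add atoms: p-toluenesulfonyl chloride, Cc1ccc(S(=O)(=O)Cl)cc1
Why: Selective sulfonylation, since the primary hydroxyl should react much faster than the hindered secondary benzylic one with one equivalent of TsCl at 0 °C.

Step 9
Reactants: 9 3,5-bis(benzyloxy)-2-[3,5,7,3',4'-penta-O-benzyl-(−)-epicatechin-4β-yl]phenyl trifluoromethanesulfonate; 15 (2R,3R)-2-(benzyloxy)-3-[4-(benzyloxy)phenyl]-3-hydroxypropyl 4-methylbenzenesulfonate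
Product: 19 3,5,7,3',4'-penta-O-benzyl-(−)-epicatechin-(4β→8)-3,5,7,4'-tetra-O-benzyl-(−)-epiafzelechin, via lithium alkoxide 16 (not isolated), via aryne 17 (not isolated), via aryllithium 18 (not isolated)
Conditions: 15 (2 equiv), n-BuLi (2 equiv), THF, −78 °C; then 9 (1 equiv); then LiTMP (1.3 equiv), −78 → 0 °C
Reagents that add atoms: none
Why: Proposed new method: LiTMP removes H4a of 9, the most acidic aryl hydrogen because it lies between the triflate and the C5 benzyloxy group, and loss of LiOTf gives aryne 17, whose triple bond can only be C4a≡C8a since C8 carries the flavanyl group. The oxygen of alkoxide 16 adds to C8a, the aryne carbon remote from the inductively withdrawing C5 benzyloxy group, so that the carbanion develops at C4a beside that oxygen (aryne distortion control); this electronic bias and the excess of 16 must override the steric shielding of C8a by the C8 substituent and the competing addition of the hindered amide. Aryllithium 18 then displaces the primary tosylate in a 6-exo-tet cyclialkylation that closes ring F, so O1–C8a forms intermolecularly and C4–C4a by ring closure in the same flask. No stereocentre is created: C2 and C3 of the lower unit arrive from 15 with retention because no bond to either carbon is broken, and the upper-unit centres are not involved. The closest known reaction types are the addition of alkoxides to arynes generated from aryl triflates by lithium amides, aryne annulations in which one partner is nucleophile and electrophile at once (salicylates giving xanthones), and the Parham cyclialkylation of ortho-lithiated aryl 3-halopropyl ethers to chromans.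

Step 10
Reactants: 19 3,5,7,3',4'-penta-O-benzyl-(−)-epicatechin-(4β→8)-3,5,7,4'-tetra-O-benzyl-(−)-epiafzelechin
Product: 20 epicatechin-(4β→8)-epiafzelechin (CNP0299023.1)
Conditions: H2 (1 atm), Pd(OH)2/C, THF/MeOH/H2O, rt
Reagents that add atoms: none
Why: Catalytic hydrogenolysis over Pd(OH)2/C should cleave all nine benzyl ethers under conditions mild enough for the ring C2–O1 bonds, the interflavan bond and every stereocentre to persist.

**Compound list**
1 | (−)-epicatechin | C1c2c(O)cc(O)cc2O[C@H](c2ccc(O)c(O)c2)[C@@H]1O | starting material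
2 | 5,7,3',4'-tetra-O-benzyl-(−)-epicatechin | C1c2c(OCc3ccccc3)cc(OCc3ccccc3)cc2O[C@H](c2ccc(OCc3ccccc3)c(OCc3ccccc3)c2)[C@@H]1O | intermediate
3 | 3,5,7,3',4'-penta-O-benzyl-(−)-epicatechin | C1c2c(OCc3ccccc3)cc(OCc3ccccc3)cc2O[C@H](c2ccc(OCc3ccccc3)c(OCc3ccccc3)c2)[C@@H]1OCc1ccccc1 | intermediate
4 | flavan-4-ylium cation of 3 as its 2,3-dichloro-5,6-dicyano-4-hydroxyphenolate ion pair | [CH+]1c2c(OCc3ccccc3)cc(OCc3ccccc3)cc2O[C@H](c2ccc(OCc3ccccc3)c(OCc3ccccc3)c2)[C@@H]1OCc1ccccc1.[O-]c1c(Cl)c(Cl)c(O)c(C#N)c1C#N | intermediate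
5 | 4β-(2-ethoxyethoxy)-3,5,7,3',4'-penta-O-benzyl-(−)-epicatechin (2,3-cis, 3,4-trans) | CCOCCO[C@H]1c2c(OCc3ccccc3)cc(OCc3ccccc3)cc2O[C@H](c2ccc(OCc3ccccc3)c(OCc3ccccc3)c2)[C@@H]1OCc1ccccc1 | intermediate
6 | 3,5-bis(benzyloxy)phenol | Oc1cc(OCc2ccccc2)cc(OCc2ccccc2)c1 | starting material
7 | flavan-4-ylium cation of 3 as its trifluoromethanesulfonate ion pair | [CH+]1c2c(OCc3ccccc3)cc(OCc3ccccc3)cc2O[C@H](c2ccc(OCc3ccccc3)c(OCc3ccccc3)c2)[C@@H]1OCc1ccccc1.[O-]S(=O)(=O)C(F)(F)F | intermediate
8 | 4β-[2,4-bis(benzyloxy)-6-hydroxyphenyl]-3,5,7,3',4'-penta-O-benzyl-(−)-epicatechin | Oc1cc(OCc2ccccc2)cc(OCc2ccccc2)c1[C@H]1c2c(OCc3ccccc3)cc(OCc3ccccc3)cc2O[C@H](c2ccc(OCc3ccccc3)c(OCc3ccccc3)c2)[C@@H]1OCc1ccccc1 | intermediate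
9 | 3,5-bis(benzyloxy)-2-[3,5,7,3',4'-penta-O-benzyl-(−)-epicatechin-4β-yl]phenyl trifluoromethanesulfonate | FC(F)(F)S(=O)(=O)Oc1cc(OCc2ccccc2)cc(OCc2ccccc2)c1[C@H]1c2c(OCc3ccccc3)cc(OCc3ccccc3)cc2O[C@H](c2ccc(OCc3ccccc3)c(OCc3ccccc3)c2)[C@@H]1OCc1ccccc1 | intermediate
10 | (S)-4-benzyl-3-[(benzyloxy)acetyl]oxazolidin-2-one | O=C(COCc1ccccc1)N1C(=O)OC[C@@H]1Cc1ccccc1 | starting material
11 | 4-(benzyloxy)benzaldehyde | O=Cc1ccc(OCc2ccccc2)cc1 | starting material
12 | (Z)-dibutylboron enolate of 10 | CCCCB(CCCC)O/C(N1C(=O)OC[C@@H]1Cc1ccccc1)=C\OCc1ccccc1 | intermediate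
13 | (S)-4-benzyl-3-[(2S,3R)-2-(benzyloxy)-3-[4-(benzyloxy)phenyl]-3-hydroxypropanoyl]oxazolidin-2-one | c1ccccc1COc1ccc([C@@H](O)[C@@H](C(=O)N2C(=O)OC[C@@H]2Cc2ccccc2)OCc2ccccc2)cc1 | intermediate
14 | (1R,2R)-2-(benzyloxy)-1-[4-(benzyloxy)phenyl]propane-1,3-diol | c1ccccc1COc1ccc([C@@H](O)[C@@H](CO)OCc2ccccc2)cc1 | intermediate
15 | (2R,3R)-2-(benzyloxy)-3-[4-(benzyloxy)phenyl]-3-hydroxypropyl 4-methylbenzenesulfonate | c1ccccc1COc1ccc([C@@H](O)[C@@H](COS(=O)(=O)c2ccc(C)cc2)OCc2ccccc2)cc1 | intermediate
16 | lithium alkoxide of 15 | c1ccccc1COc1ccc([C@@H](O[Li])[C@@H](COS(=O)(=O)c2ccc(C)cc2)OCc2ccccc2)cc1 | intermediate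
17 | ring-D aryne (C4a≡C8a): 3,5-bis(benzyloxy)-6-[penta-O-benzyl-epicatechin-4β-yl]benzyne | C1#CC(OCc2ccccc2)=CC(OCc2ccccc2)=C1[C@H]1c2c(OCc3ccccc3)cc(OCc3ccccc3)cc2O[C@H](c2ccc(OCc3ccccc3)c(OCc3ccccc3)c2)[C@@H]1OCc1ccccc1 | intermediate
18 | C4a-lithiated aryl ether from O-addition of 16 to C8a of 17 | [Li]c1c(OCc2ccccc2)cc(OCc2ccccc2)c([C@H]2c3c(OCc4ccccc4)cc(OCc4ccccc4)cc3O[C@H](c3ccc(OCc4ccccc4)c(OCc4ccccc4)c3)[C@@H]2OCc2ccccc2)c1O[C@H](c1ccc(OCc2ccccc2)cc1)[C@@H](COS(=O)(=O)c1ccc(C)cc1)OCc1ccccc1 | intermediate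
19 | 3,5,7,3',4'-penta-O-benzyl-(−)-epicatechin-(4β→8)-3,5,7,4'-tetra-O-benzyl-(−)-epiafzelechin | c1ccccc1COc1ccc([C@H]2Oc3c(c(OCc4ccccc4)cc(OCc4ccccc4)c3[C@H]3c4c(OCc5ccccc5)cc(OCc5ccccc5)cc4O[C@H](c4ccc(OCc5ccccc5)c(OCc5ccccc5)c4)[C@@H]3OCc3ccccc3)C[C@H]2OCc2ccccc2)cc1 | intermediate
20 | epicatechin-(4β→8)-epiafzelechin (CNP0299023.1) | Oc1ccc([C@H]2Oc3c(c(O)cc(O)c3[C@H]3c4c(O)cc(O)cc4O[C@H](c4ccc(O)c(O)c4)[C@@H]3O)C[C@H]2O)cc1 | target

**Totals.** Total step count: 10. Longest linear sequence: 7 steps (steps 1–5, 9, 10); the three-step branch to 15 (steps 6–8) joins at step 9.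

**Steps most likely to fail**

1. Step 9 (Proposed new method). Possible failures are addition of the amide base or of a second aryllithium to the aryne in place of the alkoxide, oxygen attack at C4a because the C8 flavanyl group shields C8a, lithiation at C6 between the two benzyloxy groups instead of at C4a, closure of the alkoxide onto its own tosylate to an oxetane before the aryne is formed, protonation of the aryllithium before ring closure, or triflyl migration instead of elimination. The fallback is the known Lewis-acid 4→8 coupling of flavan units and sets out from 5. Purchasable (−)-epiafzelechin F1 is benzylated as in steps 1 and 2: BnBr, K2CO3, DMF gives 5,7,4'-tri-O-benzyl-(−)-epiafzelechin F2, and NaH, BnBr then gives 3,5,7,4'-tetra-O-benzyl-(−)-epiafzelechin F3. F3 (4 equiv) and 5 with TMSOTf in CH2Cl2 at −78 °C should give, by attack of C8 of F3 on the β face of the C4 cation released from 5, compound 19, where the route is rejoined.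

2. Step 4. Possible failures are attack through the carbon between the two benzyloxy groups (para to the hydroxyl), O-alkylation of the phenol, or a second alkylation of the product by another cation. The fallback is a blocking-group strategy that sets out from 6. NBS in CH2Cl2 at −78 °C should brominate para to the hydroxyl and give 4-bromo-3,5-bis(benzyloxy)phenol F4, any ortho isomer being removed at this inexpensive stage. Coupling of F4 with 5 (TMSOTf, CH2Cl2, −78 °C) can then occur only ortho to the hydroxyl and should give 4β-[3-bromo-2,4-bis(benzyloxy)-6-hydroxyphenyl]-3,5,7,3',4'-penta-O-benzyl-(−)-epicatechin F5. Bromine–lithium exchange (n-BuLi, 2.2 equiv, THF, −78 °C) and protonation with MeOH remove the blocking atom and return to the route at 8.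

3. Step 10. Possible failures are incomplete cleavage of the two hindered secondary benzyl ethers, deactivation of the catalyst by the polyphenol, or over-reduction. The fallback sets out from 19 and replaces hydrogenolysis by Lewis-acid dealkylation: BCl3 with pentamethylbenzene as benzyl-cation scavenger in CH2Cl2 at −78 °C, quenched cold with MeOH, should give 20 directly. It makes no new compound (entry F0).

**Further compounds**
F1 | step 9 | (−)-epiafzelechin | Oc1ccc([C@H]2Oc3cc(O)cc(O)c3C[C@H]2O)cc1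
F2 | step 9 | 5,7,4'-tri-O-benzyl-(−)-epiafzelechin | c1ccccc1COc1ccc([C@H]2Oc3cc(OCc4ccccc4)cc(OCc4ccccc4)c3C[C@H]2O)cc1
F3 | step 9 | 3,5,7,4'-tetra-O-benzyl-(−)-epiafzelechin | c1ccccc1COc1ccc([C@H]2Oc3cc(OCc4ccccc4)cc(OCc4ccccc4)c3C[C@H]2OCc2ccccc2)cc1
F4 | step 4 | 4-bromo-3,5-bis(benzyloxy)phenol | Oc1cc(OCc2ccccc2)c(Br)c(OCc2ccccc2)c1
F5 | step 4 | 4β-[3-bromo-2,4-bis(benzyloxy)-6-hydroxyphenyl]-3,5,7,3',4'-penta-O-benzyl-(−)-epicatechin | Oc1cc(OCc2ccccc2)c(Br)c(OCc2ccccc2)c1[C@H]1c2c(OCc3ccccc3)cc(OCc3ccccc3)cc2O[C@H](c2ccc(OCc3ccccc3)c(OCc3ccccc3)c2)[C@@H]1OCc1ccccc1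
F0 | step 10 | none | none
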